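With the oxolane numbered O1, C2 (ring A), C3 (C9H2OH arm), C4 (C7' ketone to ring B) and C5, the feature exploited is that C5 is an unsubstituted methylene lying between O1 and the ketone α-carbon C4: it is a formaldehyde carbon, and C4–C5 is the bond to disconnect. One operation turns a methoxymethyl ether on the C2 oxygen into the O1=C5H2 cation and the aryl ketone into its enol silane; C4 then adds to C5, closing the oxolane and fixing C4 with the aroyl group trans to the C9 arm. The substrate is an open-chain 1,4-diaryl-4-(methoxymethoxy)butan-1-one whose C2 and C3 centres come from an Evans syn-aldol, with ring A as an electron-poor carbonate.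

Key step: step 12

Remarks on the chemistry.
(a) The locants O1, C2, C3, C4, C5, C9 and C7' denote the same atoms in every intermediate. Read from its SMILES, the target is (2S,3R,4S) in these locants, with the ring A aryl at C2 and the aroyl group at C4 both trans to the C9 arm at C3.
(b) Assumption: (4S)-4-benzyl-1,3-oxazolidin-2-one, methyl 4-chloro-4-oxobutanoate and 2-benzyloxy-1-methylpyridinium triflate are purchased.
(c) Ring A passes through the key step as a benzyl carbonate. It deactivates the ring as an ester would, has no α-hydrogen for the silyl triflate and amine to remove, and leaves in the final hydrogenolysis, so no basic deacylation has to be run on the β-alkoxy ketone.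

Step 1
Reactants: 1 syringaldehyde
Product: 2 3,5-dimethoxy-4-[(triisopropylsilyl)oxy]benzaldehyde
Conditions: iPr3SiCl, imidazole, DMF, rt
Reagents that add atoms: chlorotriisopropylsilane, CC(C)[Si](Cl)(C(C)C)C(C)C
Why: Silyl ether formation on a phenol with a chlorosilane and imidazole is routine, and the bulky triisopropylsilyl group is chosen because it should outlast the basic peroxide of step 4 and the aryllithium of step 10.

Step 2
Reactants: 3 (4S)-4-benzyl-1,3-oxazolidin-2-one; 4 methyl 4-chloro-4-oxobutanoate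
Product: 6 methyl 4-[(4S)-4-benzyl-2-oxo-1,3-oxazolidin-3-yl]-4-oxobutanoate, via N-lithio oxazolidinone 5 (not isolated)
Conditions: n-BuLi, THF, −78 °C; then 4, −78 → 0 °C
Reagents that add atoms: none
Why: N-Acylation of a lithiated oxazolidinone by an acid chloride is the standard preparation of Evans imides and is far faster than attack on the methyl ester.

Step 3
Reactants: 6 imide ester; 2 silylated aldehyde
Product: 9 (4S)-4-benzyl-3-{[(2S,3S)-2-{3,5-dimethoxy-4-[(triisopropylsilyl)oxy]phenyl}-5-oxooxolan-3-yl]carbonyl}-1,3-oxazolidin-2-one (trans lactone imide), via Z boron enolate 7 (not isolated), via boron aldolate 8 (not isolated)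
Conditions: Bu2BOTf, iPr2NEt, CH2Cl2, 0 °C; then 2, −78 °C → rt; pH 7 phosphate buffer, MeOH, H2O2, 0 °C
Reagents that add atoms: none
Why: Evans syn-aldol reaction with lactonization: soft enolization touches only the imide and gives the Z boron enolate, the closed chair transition state with the benzyl group of the (S)-auxiliary blocking one face sets C2 (S) and C3 together in the syn relationship, and on warming the aldolate oxygen acylates itself on the methyl ester to give the trans lactone, which is the 2,3-trans relationship of the target.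

Step 4
Reactants: 9 trans lactone imide
Product: 11 (2S,3S)-2-{3,5-dimethoxy-4-[(triisopropylsilyl)oxy]phenyl}-5-oxooxolane-3-carboxylic acid, via peroxy acid 10 (not isolated)
Conditions: LiOH, H2O2, THF/H2O, 0 °C; aq Na2SO3; HCl to pH 3
Reagents that add atoms: hydrogen peroxide, OO
Why: Hydroperoxide attacks the exocyclic imide carbonyl selectively (Evans auxiliary cleavage with LiOOH), sulfite reduces the peroxy acid, and any lactone opened by hydroxide should reclose on acidification because only the five-membered lactone can form, with C2 and C3 untouched.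

Step 5
Reactants: 11 lactone acid
Product: 12 (4R,5S)-5-{3,5-dimethoxy-4-[(triisopropylsilyl)oxy]phenyl}-4-(hydroxymethyl)oxolan-2-one
Conditions: BH3·SMe2, THF, 0 °C → rt; MeOH
Reagents that add atoms: none
Why: Chemoselective borane reduction takes a carboxylic acid to the primary alcohol much faster than it reduces a lactone, so only C9 is reduced and no stereocentre is touched.

Step 6
Reactants: 12 hydroxymethyl lactone
Product: 13 (4R,5S)-4-[(benzyloxy)methyl]-5-{3,5-dimethoxy-4-[(triisopropylsilyl)oxy]phenyl}oxolan-2-one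
Conditions: 2-benzyloxy-1-methylpyridinium triflate, MgO, PhCF3, 85 °C
Reagents that add atoms: 2-(benzyloxy)-1-methylpyridinium trifluoromethanesulfonate, C[n+]1ccccc1OCc1ccccc1.[O-]S(=O)(=O)C(F)(F)F
Why: O-Benzylation by thermal benzyl transfer from the 2-benzyloxypyridinium salt runs under neutral, MgO-buffered conditions without an alkoxide, which should avoid base-induced migration of the lactone onto the C9 oxygen.

Step 7
Reactants: 13 benzyl ether lactone
Product: 14 (3R,4S)-3-[(benzyloxy)methyl]-4-{3,5-dimethoxy-4-[(triisopropylsilyl)oxy]phenyl}-4-hydroxy-N-methoxy-N-methylbutanamide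
Conditions: Me3Al, MeNHOMe·HCl, CH2Cl2, 0 °C → rt; aq potassium sodium tartrate (KNaC4H4O6)
Reagents that add atoms: N,O-dimethylhydroxylamine hydrochloride, CNOC.Cl
Why: Weinreb amide formation by aminolysis of the lactone with the aluminium amide opens the ring at the acyl carbon only, so the C2–O bond and its configuration are kept.

Step 8
Reactants: 14 hydroxy amide; 15 chloromethyl methyl ether
Product: 16 (3R,4S)-3-[(benzyloxy)methyl]-4-{3,5-dimethoxy-4-[(triisopropylsilyl)oxy]phenyl}-N-methoxy-4-(methoxymethoxy)-N-methylbutanamide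
Conditions: 15, iPr2NEt, Bu4NI (cat.), CH2Cl2, 0 °C → rt
Reagents that add atoms: chloromethyl methyl ether (15), COCCl
Why: Methoxymethyl ether formation by alkylation of the secondary benzylic alcohol with the chloromethyl ether and a hindered amine caps the hydroxyl before it can relactonize and installs the carbon that becomes C5.

Step 9
Reactants: 17 4-bromo-2,6-dimethoxyphenol
Product: 18 2-(benzyloxy)-5-bromo-1,3-dimethoxybenzene
Conditions: BnBr, K2CO3, DMF, rt
Reagents that add atoms: benzyl bromide, BrCc1ccccc1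
Why: Williamson ether synthesis on the phenoxide with benzyl bromide is routine and gives an aryl bromide suited to bromine–lithium exchange.

Step 10
Reactants: 18 aryl bromide; 16 Weinreb amide
Product: 21 (3R,4S)-1-[4-(benzyloxy)-3,5-dimethoxyphenyl]-3-[(benzyloxy)methyl]-4-{3,5-dimethoxy-4-[(triisopropylsilyl)oxy]phenyl}-4-(methoxymethoxy)butan-1-one, via aryllithium 19 (not isolated), via tetrahedral lithium adduct 20 (not isolated)
Conditions: 18, n-BuLi, THF, −78 °C; then 16, −78 → −40 °C; aq NH4Cl
Reagents that add atoms: none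
Why: Bromine–lithium exchange followed by the Weinreb ketone synthesis stops at the chelated tetrahedral adduct, so one aryl group is introduced and the ketone appears only on work-up.

Step 11
Reactants: 21 silyl ether ketone
Product: 23 benzyl 4-[(1S,2R)-4-[4-(benzyloxy)-3,5-dimethoxyphenyl]-2-[(benzyloxy)methyl]-1-(methoxymethoxy)-4-oxobutyl]-2,6-dimethoxyphenyl carbonate, via tetrabutylammonium phenoxide 22 (not isolated)
Conditions: Bu4NF, THF, 0 °C; then BnOCOCl, 0 °C → rt
Reagents that add atoms: benzyl chloroformate, O=C(Cl)OCc1ccccc1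
Why: Fluoride desilylation of the aryl silyl ether and carbonate formation from the resulting phenoxide and the chloroformate in the same flask make ring A electron-poor with a group that the final hydrogenolysis removes.

Step 12
Reactants: 23 methoxymethyl ether ketone
Product: 26 benzyl 4-[(2S,3R,4S)-4-[4-(benzyloxy)-3,5-dimethoxybenzoyl]-3-[(benzyloxy)methyl]oxolan-2-yl]-2,6-dimethoxyphenyl carbonate, via enol silane 24 (not isolated), via oxocarbenium triflate 25 (not isolated)
Conditions: iPr2NEt, Me3SiOTf, CH2Cl2, 0 °C; then Me3SiOTf, −78 → −20 °C; aq NaHCO3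
Reagents that add atoms: none
Why: Proposed new method: the first charge of Me3SiOTf with iPr2NEt silylates the aryl ketone, whose only enolizable carbon is C4, to the Z enol silane 24, and the second charge silylates the unhindered methoxy oxygen of the acetal and expels Me3SiOMe, leaving the alkoxymethyl cation O1=C5H2 of 25; C4 then attacks C5 and the silyl group is returned as Me3SiOTf, so the C4–C5 bond forms and the ketone reappears. The closest known reaction types are the one-flask enol silane formation and Mukaiyama addition to dimethyl acetals with the same reagent pair, Prins closures of alkoxymethyl cations released from methoxymethyl ethers, and the enol ether to oxocarbenium closure of the Petasis–Ferrier rearrangement; an enol silane closing onto a methoxymethyl-derived cation to give a 4-acyloxolane has not been shown. The oxolane (O1, C2, C3, C4, C5) closes 5-endo with respect to the O1=C5 bond and exo with respect to the C4=C7' enol bond, the mode of Prins cyclizations, which is open to a cation because its vacant orbital on C5 can be reached within the forming ring. The new centre C4 is controlled by C3: allylic 1,3-strain keeps the C3–H bond in the enol plane, the tether through C2 brings C5 to one face only, and the aroyl group should therefore end up trans to the C9 arm, which is also the more stable arrangement. The step needs ionization of the acetal CH2–OMe bond and not of the benzylic C2–O bond, secured by the electron-poor carbonate on ring A and by the preference of the silyl group for the unhindered methoxy oxygen, and it needs carbon attack ahead of capture by the C9 benzyl ether oxygen or by ring A, secured by the much higher nucleophilicity of the enol silane and by the deactivated ring.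

Step 13
Reactants: 26 protected oxolane ketone
Product: 27 (4-hydroxy-3,5-dimethoxyphenyl)[(3S,4R,5S)-5-(4-hydroxy-3,5-dimethoxyphenyl)-4-(hydroxymethyl)oxolan-3-yl]methanone (target, CID53356211)
Conditions: H2 (1 atm), Pd/C, EtOAc/EtOH, rt
Reagents that add atoms: none
Why: Catalytic hydrogenolysis should remove both benzyl ethers and the benzyl carbonate (which then loses CO2) under neutral conditions, while the electron-rich aryl ketone and the cyclic benzylic C2–O1 ether are slow to reduce at one atmosphere in a neutral solvent and no stereocentre is touched.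

Compound list

1 | syringaldehyde (4-hydroxy-3,5-dimethoxybenzaldehyde) | COc1cc(C=O)cc(OC)c1O | starting material
2 | 3,5-dimethoxy-4-[(triisopropylsilyl)oxy]benzaldehyde | COc1cc(C=O)cc(OC)c1O[Si](C(C)C)(C(C)C)C(C)C | intermediate
3 | (4S)-4-benzyl-1,3-oxazolidin-2-one | O=C1N[C@@H](Cc2ccccc2)CO1 | starting material
4 | methyl 4-chloro-4-oxobutanoate | COC(=O)CCC(Cl)=O | starting material
5 | N-lithio-(4S)-4-benzyl-1,3-oxazolidin-2-one | [Li]N1[C@@H](Cc2ccccc2)COC1=O | intermediate
6 | methyl 4-[(4S)-4-benzyl-2-oxo-1,3-oxazolidin-3-yl]-4-oxobutanoate | COC(=O)CCC(=O)N1[C@@H](Cc2ccccc2)COC1=O | intermediate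
7 | (Z)-dibutylboron enolate of 6 (boron on the imide enolate oxygen, CH2CO2Me cis to that oxygen) | COC(=O)C/C=C(\OB(CCCC)CCCC)N1[C@@H](Cc2ccccc2)COC1=O | intermediate
8 | methyl (3S,4S)-3-{[(4S)-4-benzyl-2-oxo-1,3-oxazolidin-3-yl]carbonyl}-4-[(dibutylboranyl)oxy]-4-{3,5-dimethoxy-4-[(triisopropylsilyl)oxy]phenyl}butanoate (syn boron aldolate) | COC(=O)C[C@H](C(=O)N1[C@@H](Cc2ccccc2)COC1=O)[C@H](OB(CCCC)CCCC)c1cc(OC)c(O[Si](C(C)C)(C(C)C)C(C)C)c(OC)c1 | intermediate
9 | (4S)-4-benzyl-3-{[(2S,3S)-2-{3,5-dimethoxy-4-[(triisopropylsilyl)oxy]phenyl}-5-oxooxolan-3-yl]carbonyl}-1,3-oxazolidin-2-one (aryl and acyl trans) | O=C1C[C@H](C(=O)N2[C@@H](Cc3ccccc3)COC2=O)[C@@H](c2cc(OC)c(O[Si](C(C)C)(C(C)C)C(C)C)c(OC)c2)O1 | intermediate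
10 | (2S,3S)-2-{3,5-dimethoxy-4-[(triisopropylsilyl)oxy]phenyl}-5-oxooxolane-3-carboperoxoic acid (present as its lithium salt) | O=C1C[C@H](C(=O)OO)[C@@H](c2cc(OC)c(O[Si](C(C)C)(C(C)C)C(C)C)c(OC)c2)O1 | intermediate
11 | (2S,3S)-2-{3,5-dimethoxy-4-[(triisopropylsilyl)oxy]phenyl}-5-oxooxolane-3-carboxylic acid | O=C1C[C@H](C(=O)O)[C@@H](c2cc(OC)c(O[Si](C(C)C)(C(C)C)C(C)C)c(OC)c2)O1 | intermediate
12 | (4R,5S)-5-{3,5-dimethoxy-4-[(triisopropylsilyl)oxy]phenyl}-4-(hydroxymethyl)oxolan-2-one | O=C1C[C@H](CO)[C@@H](c2cc(OC)c(O[Si](C(C)C)(C(C)C)C(C)C)c(OC)c2)O1 | intermediate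
13 | (4R,5S)-4-[(benzyloxy)methyl]-5-{3,5-dimethoxy-4-[(triisopropylsilyl)oxy]phenyl}oxolan-2-one | O=C1C[C@H](COCc2ccccc2)[C@@H](c2cc(OC)c(O[Si](C(C)C)(C(C)C)C(C)C)c(OC)c2)O1 | intermediate
14 | (3R,4S)-3-[(benzyloxy)methyl]-4-{3,5-dimethoxy-4-[(triisopropylsilyl)oxy]phenyl}-4-hydroxy-N-methoxy-N-methylbutanamide | CON(C)C(=O)C[C@H](COCc1ccccc1)[C@H](O)c1cc(OC)c(O[Si](C(C)C)(C(C)C)C(C)C)c(OC)c1 | intermediate
15 | chloromethyl methyl ether | COCCl | starting material
16 | (3R,4S)-3-[(benzyloxy)methyl]-4-{3,5-dimethoxy-4-[(triisopropylsilyl)oxy]phenyl}-N-methoxy-4-(methoxymethoxy)-N-methylbutanamide | CON(C)C(=O)C[C@H](COCc1ccccc1)[C@H](OCOC)c1cc(OC)c(O[Si](C(C)C)(C(C)C)C(C)C)c(OC)c1 | intermediate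
17 | 4-bromo-2,6-dimethoxyphenol | COc1cc(Br)cc(OC)c1O | starting material
18 | 2-(benzyloxy)-5-bromo-1,3-dimethoxybenzene | COc1cc(Br)cc(OC)c1OCc1ccccc1 | intermediate
19 | [4-(benzyloxy)-3,5-dimethoxyphenyl]lithium | [Li]c1cc(OC)c(OCc2ccccc2)c(OC)c1 | intermediate
20 | lithium (3R,4S)-1-[4-(benzyloxy)-3,5-dimethoxyphenyl]-3-[(benzyloxy)methyl]-4-{3,5-dimethoxy-4-[(triisopropylsilyl)oxy]phenyl}-1-[methoxy(methyl)amino]-4-(methoxymethoxy)butan-1-olate (C1 not assigned) | COc1cc(C(O[Li])(N(C)OC)C[C@H](COCc2ccccc2)[C@H](OCOC)c2cc(OC)c(O[Si](C(C)C)(C(C)C)C(C)C)c(OC)c2)cc(OC)c1OCc1ccccc1 | intermediate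
21 | (3R,4S)-1-[4-(benzyloxy)-3,5-dimethoxyphenyl]-3-[(benzyloxy)methyl]-4-{3,5-dimethoxy-4-[(triisopropylsilyl)oxy]phenyl}-4-(methoxymethoxy)butan-1-one | COc1cc(C(=O)C[C@H](COCc2ccccc2)[C@H](OCOC)c2cc(OC)c(O[Si](C(C)C)(C(C)C)C(C)C)c(OC)c2)cc(OC)c1OCc1ccccc1 | intermediate
22 | tetrabutylammonium 4-[(1S,2R)-4-[4-(benzyloxy)-3,5-dimethoxyphenyl]-2-[(benzyloxy)methyl]-1-(methoxymethoxy)-4-oxobutyl]-2,6-dimethoxyphenolate | COc1cc(C(=O)C[C@H](COCc2ccccc2)[C@H](OCOC)c2cc(OC)c([O-])c(OC)c2)cc(OC)c1OCc1ccccc1.CCCC[N+](CCCC)(CCCC)CCCC | intermediate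
23 | benzyl 4-[(1S,2R)-4-[4-(benzyloxy)-3,5-dimethoxyphenyl]-2-[(benzyloxy)methyl]-1-(methoxymethoxy)-4-oxobutyl]-2,6-dimethoxyphenyl carbonate (precursor of the key step) | COc1cc(C(=O)C[C@H](COCc2ccccc2)[C@H](OCOC)c2cc(OC)c(OC(=O)OCc3ccccc3)c(OC)c2)cc(OC)c1OCc1ccccc1 | intermediate
24 | (Z)-trimethylsilyl enol ether of 23 (C4=C7', silyloxy cis to C3) | COc1cc(/C(O[Si](C)(C)C)=C/[C@H](COCc2ccccc2)[C@H](OCOC)c2cc(OC)c(OC(=O)OCc3ccccc3)c(OC)c2)cc(OC)c1OCc1ccccc1 | intermediate
25 | enol silane 24 with the acetal ionized to the O1=C5H2 methylideneoxonium ion, as its triflate | COc1cc(/C(O[Si](C)(C)C)=C/[C@H](COCc2ccccc2)[C@H]([O+]=C)c2cc(OC)c(OC(=O)OCc3ccccc3)c(OC)c2)cc(OC)c1OCc1ccccc1.[O-]S(=O)(=O)C(F)(F)F | intermediate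
26 | benzyl 4-[(2S,3R,4S)-4-[4-(benzyloxy)-3,5-dimethoxybenzoyl]-3-[(benzyloxy)methyl]oxolan-2-yl]-2,6-dimethoxyphenyl carbonate (2,3-trans, 3,4-trans) | COc1cc(C(=O)[C@@H]2CO[C@H](c3cc(OC)c(OC(=O)OCc4ccccc4)c(OC)c3)[C@H]2COCc2ccccc2)cc(OC)c1OCc1ccccc1 | intermediate
27 | (4-hydroxy-3,5-dimethoxyphenyl)[(3S,4R,5S)-5-(4-hydroxy-3,5-dimethoxyphenyl)-4-(hydroxymethyl)oxolan-3-yl]methanone | COc1cc(C(=O)[C@@H]2CO[C@H](c3cc(OC)c(O)c(OC)c3)[C@H]2CO)cc(OC)c1O | target

Total step count: 13 steps.
Longest linear sequence: 11 steps from syringaldehyde 1 (steps 1, 3, 4, 5, 6, 7, 8, 10, 11, 12, 13).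

Steps most likely to fail

Step 12 (carries the new method). The silyl triflate may ionize the acetal at the other oxygen and merely strip the protecting group. The cation may be captured by the C9 benzyl ether oxygen or by ring A instead of by C4. Late re-enolization of the product may erode the configuration at C4. The fallback uses known chemistry only: C5 is brought in as free formaldehyde and the ring is closed at the other carbon–oxygen bond. It sets out from 21. LiN(SiMe3)2 in THF at −78 °C gives the lithium enolate F1, and gaseous formaldehyde (cracked from paraformaldehyde) followed by aqueous NH4Cl gives the β-hydroxy ketone F2 by an aldol addition, as a mixture at C4. Camphorsulfonic acid in CH2Cl2 at room temperature then ionizes the benzylic C2 methoxymethyl ether of the still electron-rich silyloxy ring A, and the C5 hydroxyl closes the ring. This is the acid-mediated benzylic etherification used for 2-aryloxolanes, and it should give the oxolane silyl ether F3 with C2 and C4 settling trans to the C9 arm under thermodynamic control (a trace of DBU if C4 needs help). Bu4NF and then benzyl chloroformate, as in step 11, pass through the tetrabutylammonium phenoxide F4 to 26, where the route is rejoined.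

Step 7. The γ-hydroxy amide may close back to the lactone during work-up, chromatography or the slow capping of step 8, so that material cycles between 13 and 14. The fallback avoids the amide and adds the aryl group to the lactone itself. It sets out from 13. Aryllithium 19 (from 18 and n-BuLi in THF at −78 °C) adds once to the lactone carbonyl at −78 °C to give the lithium lactolate F5, which on aqueous NH4Cl work-up gives the γ-hydroxy aryl ketone F6. Methoxymethylation of F6 under the conditions of step 8 gives 21, where the route is rejoined; steps 7, 8 and 10 are replaced by two operations.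

Step 13. Over-reduction of the aryl ketone, or hydrogenolytic opening of the benzylic C2–O1 bond, may set in before the last benzyl group has gone. The fallback uses neither hydrogen nor a metal catalyst and sets out from 26. K2CO3 in methanol at 0 °C methanolyses the aryl carbonate to the phenol bis(benzyl ether) F7; C4, if it equilibrates, stays trans. BCl3 with pentamethylbenzene in CH2Cl2 at −78 °C (Lewis acid debenzylation with a cation scavenger) then removes both benzyl ethers without touching the ketone, the aryl methyl ethers or the oxolane, and gives 27.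

Further compounds

F1 | step 12 | lithium (Z)-enolate of 21 (C4=C7', lithium on the enolate oxygen) | COc1cc(/C(O[Li])=C/[C@H](COCc2ccccc2)[C@H](OCOC)c2cc(OC)c(O[Si](C(C)C)(C(C)C)C(C)C)c(OC)c2)cc(OC)c1OCc1ccccc1
F2 | step 12 | (3R,4S)-1-[4-(benzyloxy)-3,5-dimethoxyphenyl]-3-[(benzyloxy)methyl]-4-{3,5-dimethoxy-4-[(triisopropylsilyl)oxy]phenyl}-2-(hydroxymethyl)-4-(methoxymethoxy)butan-1-one (mixture at C2 of the chain) | COc1cc(C(=O)C(CO)[C@H](COCc2ccccc2)[C@H](OCOC)c2cc(OC)c(O[Si](C(C)C)(C(C)C)C(C)C)c(OC)c2)cc(OC)c1OCc1ccccc1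
F3 | step 12 | [4-(benzyloxy)-3,5-dimethoxyphenyl][(3S,4R,5S)-4-[(benzyloxy)methyl]-5-{3,5-dimethoxy-4-[(triisopropylsilyl)oxy]phenyl}oxolan-3-yl]methanone | COc1cc(C(=O)[C@@H]2CO[C@H](c3cc(OC)c(O[Si](C(C)C)(C(C)C)C(C)C)c(OC)c3)[C@H]2COCc2ccccc2)cc(OC)c1OCc1ccccc1
F4 | step 12 | tetrabutylammonium 4-[(2S,3R,4S)-4-[4-(benzyloxy)-3,5-dimethoxybenzoyl]-3-[(benzyloxy)methyl]oxolan-2-yl]-2,6-dimethoxyphenolate | COc1cc(C(=O)[C@@H]2CO[C@H](c3cc(OC)c([O-])c(OC)c3)[C@H]2COCc2ccccc2)cc(OC)c1OCc1ccccc1.CCCC[N+](CCCC)(CCCC)CCCC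
F5 | step 7 | lithium (4R,5S)-2-[4-(benzyloxy)-3,5-dimethoxyphenyl]-4-[(benzyloxy)methyl]-5-{3,5-dimethoxy-4-[(triisopropylsilyl)oxy]phenyl}oxolan-2-olate (C2 of the lactolate not assigned) | COc1cc(C2(O[Li])C[C@H](COCc3ccccc3)[C@@H](c3cc(OC)c(O[Si](C(C)C)(C(C)C)C(C)C)c(OC)c3)O2)cc(OC)c1OCc1ccccc1
F6 | step 7 | (3R,4S)-1-[4-(benzyloxy)-3,5-dimethoxyphenyl]-3-[(benzyloxy)methyl]-4-{3,5-dimethoxy-4-[(triisopropylsilyl)oxy]phenyl}-4-hydroxybutan-1-one | COc1cc(C(=O)C[C@H](COCc2ccccc2)[C@H](O)c2cc(OC)c(O[Si](C(C)C)(C(C)C)C(C)C)c(OC)c2)cc(OC)c1OCc1ccccc1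
F7 | step 13 | [4-(benzyloxy)-3,5-dimethoxyphenyl][(3S,4R,5S)-4-[(benzyloxy)methyl]-5-(4-hydroxy-3,5-dimethoxyphenyl)oxolan-3-yl]methanone | COc1cc(C(=O)[C@@H]2CO[C@H](c3cc(OC)c(O)c(OC)c3)[C@H]2COCc2ccccc2)cc(OC)c1OCc1ccccc1
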